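**Retrosynthetic overview**
- Mururin C (20) comes from its tribenzyl ether 19 by BCl3 debenzylation; 19 from C3 formylation of benzofuran 17; 17 from benzofuran-4-ol 15 by removal of the C4 oxygen through its triflate.
- Ring A (C3a, C4, C5, C6, C7, C7a) carries OMe on C7, next to the furan carbon C7a, and the propyl chain on C5. This 1,3 pattern is what a furyl(methoxy)carbene carbon (C7), a terminal alkyne (C6–H, C5–chain) and one CO (C4) leave behind, so ring A of 15 is cut at C6–C7, C4–C5 and C3a–C4 into carbene complex 11 and alkyne 13.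
- Complex 11 comes from 2-arylfuran 7 (C5 lithiation, Cr(CO)6, Me3OBF4); 7 from keto acetal 6 by cyclodehydration; 6 from dibenzylated 5-hydroxyvanillin 2 and Grignard reagent 4.
- Ring order: the aryl ring is bought, the furan ring is closed in step 4, and benzo ring A is closed last in step 7.

Key step: step 7

Remark: the target has no stereocentre; the carbinol carbon of 5 is formed racemic and is removed by the oxidation in step 3.

**Step 1**
Reactants: 1 3,4-dihydroxy-5-methoxybenzaldehyde
Product: 2 3,4-bis(benzyloxy)-5-methoxybenzaldehyde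
Conditions: BnBr (2.4 equiv), K2CO3, DMF, 60 °C
Reagents that add atoms: benzyl bromide, BrCc1ccccc1
Why: Williamson ether synthesis; carbonate deprotonates both phenols, which displace bromide from benzyl bromide, and the aldehyde is untouched.

**Step 2**
Reactants: 2 3,4-bis(benzyloxy)-5-methoxybenzaldehyde; 3 2-(2-bromoethyl)-1,3-dioxolane
Product: 5 1-[3,4-bis(benzyloxy)-5-methoxyphenyl]-3-(1,3-dioxolan-2-yl)propan-1-ol (racemic), via Grignard reagent 4 (not isolated)
Conditions: 3, Mg, THF, 25–30 °C; then 2, THF, −20 → 0 °C; aq. NH4Cl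
Reagents that add atoms: none
Why: Grignard addition to an aryl aldehyde; the dioxolanylethyl Grignard reagent is stable below about 30 °C, and the racemic carbinol centre is of no consequence because step 3 oxidises it.

**Step 3**
Reactants: 5 1-[3,4-bis(benzyloxy)-5-methoxyphenyl]-3-(1,3-dioxolan-2-yl)propan-1-ol
Product: 6 1-[3,4-bis(benzyloxy)-5-methoxyphenyl]-3-(1,3-dioxolan-2-yl)propan-1-one
Conditions: Dess–Martin periodinane, CH2Cl2, 0 °C → rt
Reagents that add atoms: none
Why: Dess–Martin oxidation of a secondary benzylic alcohol to the aryl ketone under nearly neutral conditions that leave the dioxolane and the benzyl ethers alone.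

**Step 4**
Reactants: 6 1-[3,4-bis(benzyloxy)-5-methoxyphenyl]-3-(1,3-dioxolan-2-yl)propan-1-one
Product: 7 2-[3,4-bis(benzyloxy)-5-methoxyphenyl]furan
Conditions: p-TsOH·H2O (cat.), toluene, 80 °C
Reagents that add atoms: none
Why: Paal–Knorr-type furan synthesis; acid opens the dioxolane of this masked 1,4-keto aldehyde to an oxocarbenium ion, the ketone oxygen closes the five-membered ring, and loss of ethylene glycol with aromatisation gives the 2-arylfuran.

**Step 5**
Reactants: 7 2-[3,4-bis(benzyloxy)-5-methoxyphenyl]furan; 8 chromium hexacarbonyl, Cr(CO)6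
Product: 11 pentacarbonyl{[5-(3,4-bis(benzyloxy)-5-methoxyphenyl)furan-2-yl](methoxy)methylidene}chromium, via 5-lithiofuran 9 (not isolated), via lithium acylchromate 10 (not isolated)
Conditions: n-BuLi, THF, −78 → −20 °C; Cr(CO)6, −78 °C → rt; evaporate; Me3OBF4, CH2Cl2, 0 °C
Reagents that add atoms: trimethyloxonium tetrafluoroborate, C[O+](C)C.F[B-](F)(F)F
Why: Fischer carbene synthesis; the free α-position C5 of the furan is the most acidic C–H and is lithiated, the furyllithium adds to a CO ligand of Cr(CO)6, and the hard oxonium salt methylates the acylchromate on oxygen.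

**Step 6**
Reactants: 12 pent-4-yn-1-ol
Product: 13 5-(benzyloxy)pent-1-yne
Conditions: NaH (1.05 equiv), THF, 0 °C; BnBr, n-Bu4NI (cat.), rt
Reagents that add atoms: benzyl bromide, BrCc1ccccc1
Why: Williamson ether synthesis; NaH removes the hydroxyl proton, which is far more acidic than the alkyne C–H, and the alkoxide is benzylated.

**Step 7**
Reactants: 11 pentacarbonyl{[5-(3,4-bis(benzyloxy)-5-methoxyphenyl)furan-2-yl](methoxy)methylidene}chromium; 13 5-(benzyloxy)pent-1-yne (1.5–2 equiv)
Product: 15 2-[3,4-bis(benzyloxy)-5-methoxyphenyl]-5-[3-(benzyloxy)propyl]-7-methoxy-1-benzofuran-4-ol, via arene–Cr(CO)3 complex 14 (not isolated)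
Conditions: degassed THF (0.05 M), 60 °C, Ar; then air, Et2O, rt; silica filtration; 15 is taken on without storage
Reagents that add atoms: none
Why: Dötz benzannulation: thermal loss of one CO from 11 lets alkyne 13 insert into the Cr=C bond (forming C6–C7) to give a vinylcarbene, CO insertion (forming C4–C5) gives a chromium-bound dienylketene, and a six-electron electrocyclisation of the ketene carbon onto furan C3 (forming C3a–C4) closes ring A, after which tautomerisation gives the phenol as its Cr(CO)3 complex 14 and air frees it. The closest known reaction type is the benzannulation of 2-furyl(alkoxy)carbene complexes of zerovalent chromium with terminal alkynes to 4-hydroxy-7-alkoxybenzofurans. No stereocentre is formed. The step needs alkyne regioselectivity: for steric reasons the larger alkyne substituent ends next to the CO-derived carbon and away from the C–OMe carbon, which places the chain on C5 and H on C6 and is reliable for terminal alkynes. It also needs CO insertion to win over cyclopentannulation, which chromium, an alkoxy carbene and THF as solvent favour. The 5-aryl group lies far from the reacting C2–C3 edge of the furan.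

**Step 8**
Reactants: 15 2-[3,4-bis(benzyloxy)-5-methoxyphenyl]-5-[3-(benzyloxy)propyl]-7-methoxy-1-benzofuran-4-ol
Product: 16 2-[3,4-bis(benzyloxy)-5-methoxyphenyl]-5-[3-(benzyloxy)propyl]-7-methoxy-1-benzofuran-4-yl trifluoromethanesulfonate
Conditions: Tf2O, pyridine, CH2Cl2, 0 °C
Reagents that add atoms: trifluoromethanesulfonic anhydride, O=S(=O)(OS(=O)(=O)C(F)(F)F)C(F)(F)F
Why: O-sulfonylation of the phenol turns the C4–O bond into a leaving group for palladium and also removes the oxidation-prone hydroquinone monoether.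

**Step 9**
Reactants: 16 2-[3,4-bis(benzyloxy)-5-methoxyphenyl]-5-[3-(benzyloxy)propyl]-7-methoxy-1-benzofuran-4-yl trifluoromethanesulfonate
Product: 17 2-[3,4-bis(benzyloxy)-5-methoxyphenyl]-5-[3-(benzyloxy)propyl]-7-methoxy-1-benzofuran
Conditions: Pd(OAc)2 (5 mol %), 1,1'-bis(diphenylphosphino)ferrocene (dppf), HCO2H, Et3N, DMF, 70 °C
Reagents that add atoms: none
Why: Palladium-catalysed formate reduction of an aryl triflate (oxidative addition of zerovalent palladium, formate exchange, decarboxylation to Pd–H, reductive elimination); the homogeneous catalyst does not hydrogenolyse benzyl ethers.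

**Step 10**
Reactants: 17 2-[3,4-bis(benzyloxy)-5-methoxyphenyl]-5-[3-(benzyloxy)propyl]-7-methoxy-1-benzofuran
Product: 19 2-[3,4-bis(benzyloxy)-5-methoxyphenyl]-5-[3-(benzyloxy)propyl]-7-methoxy-1-benzofuran-3-carbaldehyde, via iminium chloride 18 (not isolated)
Conditions: POCl3, DMF, 0 → 60 °C; then ice–H2O
Reagents that add atoms: N,N-dimethylformamide, CN(C)C=O; water, O
Why: Vilsmeier–Haack formylation; C3 of the 2-arylbenzofuran is the most nucleophilic carbon because attack there gives a cation stabilised by O1 and by the 2-aryl group, and water hydrolyses the iminium salt to the aldehyde.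

**Step 11**
Reactants: 19 2-[3,4-bis(benzyloxy)-5-methoxyphenyl]-5-[3-(benzyloxy)propyl]-7-methoxy-1-benzofuran-3-carbaldehyde
Product: 20 Mururin C, 2-(3,4-dihydroxy-5-methoxyphenyl)-5-(3-hydroxypropyl)-7-methoxy-1-benzofuran-3-carbaldehyde
Conditions: BCl3 (1 M in CH2Cl2, excess), pentamethylbenzene, CH2Cl2, −78 → −20 °C; then H2O
Reagents that add atoms: none
Why: Lewis-acid debenzylation with BCl3 and pentamethylbenzene as a non-basic benzyl-cation scavenger should cleave the two aryl benzyl ethers and the alkyl benzyl ether at low temperature while the two aryl methyl ethers, the aldehyde and the benzofuran stay intact.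

**Compound list**
1 | 3,4-dihydroxy-5-methoxybenzaldehyde (5-hydroxyvanillin) | COc1cc(C=O)cc(O)c1O | starting material
2 | 3,4-bis(benzyloxy)-5-methoxybenzaldehyde | COc1cc(C=O)cc(OCc2ccccc2)c1OCc1ccccc1 | intermediate
3 | 2-(2-bromoethyl)-1,3-dioxolane | BrCCC1OCCO1 | starting material
4 | [2-(1,3-dioxolan-2-yl)ethyl]magnesium bromide | Br[Mg]CCC1OCCO1 | intermediate
5 | 1-[3,4-bis(benzyloxy)-5-methoxyphenyl]-3-(1,3-dioxolan-2-yl)propan-1-ol, racemic | COc1cc(C(O)CCC2OCCO2)cc(OCc2ccccc2)c1OCc1ccccc1 | intermediate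
6 | 1-[3,4-bis(benzyloxy)-5-methoxyphenyl]-3-(1,3-dioxolan-2-yl)propan-1-one | COc1cc(C(=O)CCC2OCCO2)cc(OCc2ccccc2)c1OCc1ccccc1 | intermediate
7 | 2-[3,4-bis(benzyloxy)-5-methoxyphenyl]furan | COc1cc(-c2ccco2)cc(OCc2ccccc2)c1OCc1ccccc1 | intermediate
8 | chromium hexacarbonyl, Cr(CO)6 | O=C=[Cr](=C=O)(=C=O)(=C=O)(=C=O)=C=O | starting material
9 | {5-[3,4-bis(benzyloxy)-5-methoxyphenyl]furan-2-yl}lithium | [Li]c1ccc(-c2cc(OC)c(OCc3ccccc3)c(OCc3ccccc3)c2)o1 | intermediate
10 | lithium pentacarbonyl{[5-(3,4-bis(benzyloxy)-5-methoxyphenyl)furan-2-yl]carbonyl}chromate (acylchromate) | [Li+].[O-]C(c1ccc(-c2cc(OC)c(OCc3ccccc3)c(OCc3ccccc3)c2)o1)=[Cr](=C=O)(=C=O)(=C=O)(=C=O)=C=O | intermediate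
11 | pentacarbonyl{[5-(3,4-bis(benzyloxy)-5-methoxyphenyl)furan-2-yl](methoxy)methylidene}chromium | COC(c1ccc(-c2cc(OC)c(OCc3ccccc3)c(OCc3ccccc3)c2)o1)=[Cr](=C=O)(=C=O)(=C=O)(=C=O)=C=O | intermediate
12 | pent-4-yn-1-ol | C#CCCCO | starting material
13 | 5-(benzyloxy)pent-1-yne | C#CCCCOCc1ccccc1 | intermediate
14 | tricarbonylchromium complex of 15, Cr(CO)3 η6-bound to ring A (metal fragment written as a separate component) | COc1cc(CCCOCc2ccccc2)c(O)c2cc(-c3cc(OC)c(OCc4ccccc4)c(OCc4ccccc4)c3)oc12.O=C=[Cr](=C=O)=C=O | intermediate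
15 | 2-[3,4-bis(benzyloxy)-5-methoxyphenyl]-5-[3-(benzyloxy)propyl]-7-methoxy-1-benzofuran-4-ol | COc1cc(CCCOCc2ccccc2)c(O)c2cc(-c3cc(OC)c(OCc4ccccc4)c(OCc4ccccc4)c3)oc12 | intermediate
16 | 2-[3,4-bis(benzyloxy)-5-methoxyphenyl]-5-[3-(benzyloxy)propyl]-7-methoxy-1-benzofuran-4-yl trifluoromethanesulfonate | COc1cc(CCCOCc2ccccc2)c(OS(=O)(=O)C(F)(F)F)c2cc(-c3cc(OC)c(OCc4ccccc4)c(OCc4ccccc4)c3)oc12 | intermediate
17 | 2-[3,4-bis(benzyloxy)-5-methoxyphenyl]-5-[3-(benzyloxy)propyl]-7-methoxy-1-benzofuran | COc1cc(CCCOCc2ccccc2)cc2cc(-c3cc(OC)c(OCc4ccccc4)c(OCc4ccccc4)c3)oc12 | intermediate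
18 | N-({2-[3,4-bis(benzyloxy)-5-methoxyphenyl]-5-[3-(benzyloxy)propyl]-7-methoxy-1-benzofuran-3-yl}methylidene)-N-methylmethanaminium chloride | COc1cc(CCCOCc2ccccc2)cc2c(C=[N+](C)C)c(-c3cc(OC)c(OCc4ccccc4)c(OCc4ccccc4)c3)oc12.[Cl-] | intermediate
19 | 2-[3,4-bis(benzyloxy)-5-methoxyphenyl]-5-[3-(benzyloxy)propyl]-7-methoxy-1-benzofuran-3-carbaldehyde | COc1cc(CCCOCc2ccccc2)cc2c(C=O)c(-c3cc(OC)c(OCc4ccccc4)c(OCc4ccccc4)c3)oc12 | intermediate
20 | Mururin C, 2-(3,4-dihydroxy-5-methoxyphenyl)-5-(3-hydroxypropyl)-7-methoxy-1-benzofuran-3-carbaldehyde | COc1cc(-c2oc3c(OC)cc(CCCO)cc3c2C=O)cc(O)c1O | target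

**Step count**
Total: 11 steps. Longest linear sequence: 10 steps (steps 1–5 and 7–11 from compound 1); step 6 is a one-step branch.

**Steps most likely to fail**

1. Step 7. CO insertion may lose to direct cyclisation of the vinylcarbene onto the furan (cyclopentannulation) or to a second alkyne insertion, and the electron-rich hydroquinone monoether may be over-oxidised to the 4,7-quinone while air strips the metal. The fallback sets out from aldehyde 2 and comes back at 17, so steps 8 and 9 fall away. Aldehyde 2 is homologated with dimethyl (1-diazo-2-oxopropyl)phosphonate (K2CO3, MeOH, rt; Ohira–Bestmann reaction) to 1,2-bis(benzyloxy)-5-ethynyl-3-methoxybenzene F1. Commercial dihydroconiferyl alcohol (4-(3-hydroxypropyl)-2-methoxyphenol, COc1cc(CCCO)ccc1O) is iodinated ortho to the phenol (I2, NaHCO3, THF/H2O) to 4-(3-hydroxypropyl)-2-iodo-6-methoxyphenol F2. Sonogashira coupling of F1 and F2 (PdCl2(PPh3)2, CuI, Et3N, DMF, 70 °C) gives 2-{[3,4-bis(benzyloxy)-5-methoxyphenyl]ethynyl}-4-(3-hydroxypropyl)-6-methoxyphenol F3. F3 should close in the same flask, by attack of the phenol oxygen on the alkyne, to 3-{2-[3,4-bis(benzyloxy)-5-methoxyphenyl]-7-methoxy-1-benzofuran-5-yl}propan-1-ol F4. Benzylation of the primary alcohol (NaH, BnBr, THF) then gives 17.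

2. Step 10. The weak chloroiminium electrophile may react slowly at C3, which is flanked by the 2-aryl group and C4–H. At the higher temperature then needed, formylation of the trioxygenated aryl ring or of C6 on ring A may compete. The fallback sets out from 17 and comes back at 19. Iodination with N-iodosuccinimide (MeCN, 0 °C) should give 2-[3,4-bis(benzyloxy)-5-methoxyphenyl]-5-[3-(benzyloxy)propyl]-3-iodo-7-methoxy-1-benzofuran F5. Iodine–magnesium exchange with i-PrMgCl·LiCl (THF, −20 → 0 °C) gives the 3-benzofuranylmagnesium chloride F6, which, unlike the 3-lithio species, should not ring-open. Quenching with DMF and then aq. NH4Cl gives aldehyde 19.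

3. Step 5. n-BuLi may remove a benzylic OCH2 proton, followed by Wittig rearrangement, or metalate the aryl ring next to an ether oxygen in competition with deprotonation of furan C5–H. The fallback sets out from 7 and comes back at 9 within step 5. Bromination of the furan α-position with N-bromosuccinimide (DMF, −20 °C) gives 2-[3,4-bis(benzyloxy)-5-methoxyphenyl]-5-bromofuran F7, used at once. Bromine–lithium exchange with n-BuLi (THF, −78 °C) is faster than any deprotonation and gives furyllithium 9, which is carried on with Cr(CO)6 and Me3OBF4 as before.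

**Further compounds**
F1 | step 7 | 1,2-bis(benzyloxy)-5-ethynyl-3-methoxybenzene | C#Cc1cc(OC)c(OCc2ccccc2)c(OCc2ccccc2)c1
F2 | step 7 | 4-(3-hydroxypropyl)-2-iodo-6-methoxyphenol | COc1cc(CCCO)cc(I)c1O
F3 | step 7 | 2-{[3,4-bis(benzyloxy)-5-methoxyphenyl]ethynyl}-4-(3-hydroxypropyl)-6-methoxyphenol | COc1cc(CCCO)cc(C#Cc2cc(OC)c(OCc3ccccc3)c(OCc3ccccc3)c2)c1O
F4 | step 7 | 3-{2-[3,4-bis(benzyloxy)-5-methoxyphenyl]-7-methoxy-1-benzofuran-5-yl}propan-1-ol | COc1cc(CCCO)cc2cc(-c3cc(OC)c(OCc4ccccc4)c(OCc4ccccc4)c3)oc12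
F5 | step 10 | 2-[3,4-bis(benzyloxy)-5-methoxyphenyl]-5-[3-(benzyloxy)propyl]-3-iodo-7-methoxy-1-benzofuran | COc1cc(CCCOCc2ccccc2)cc2c(I)c(-c3cc(OC)c(OCc4ccccc4)c(OCc4ccccc4)c3)oc12
F6 | step 10 | {2-[3,4-bis(benzyloxy)-5-methoxyphenyl]-5-[3-(benzyloxy)propyl]-7-methoxy-1-benzofuran-3-yl}magnesium chloride | COc1cc(CCCOCc2ccccc2)cc2c([Mg]Cl)c(-c3cc(OC)c(OCc4ccccc4)c(OCc4ccccc4)c3)oc12
F7 | step 5 | 2-[3,4-bis(benzyloxy)-5-methoxyphenyl]-5-bromofuran | COc1cc(-c2ccc(Br)o2)cc(OCc2ccccc2)c1OCc1ccccc1
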